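Retrosynthetic overview
1. Endgame: the C17 acid is unmasked from a 2-(trimethylsilyl)ethyl ester; the butenolide ring is attached preformed by cross-metathesis of a 9β-allyl group with α-methylene-γ-butyrolactone followed by exo-to-endo alkene migration; the C6 ester comes from acylation of the 6α-alcohol.
2. Ring B decoration is drawn from a single C8 ketone of a trans-decalin: C9 allylation with thermodynamic equilibration, C6 oxygenation by α-face conjugate borylation of the C6=C7 enone, and C7=C8–C17 by carbonylation of the C7-ene enol triflate.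
3. Key disconnection: the C2–C3 bond of ring A, closed by ring-closing metathesis (then hydrogenation) between a 1,1-dimethylallyl group on C5 and an allyl group on C10 of a monocyclic ring B silyl enol ether.
4. Enabling feature: C2 and C3 are the only adjacent, unfunctionalised CH2 carbons of ring A, and each lies one carbon from a quaternary carbon (C4 with its gem-dimethyl group, C10 with its angular methyl group) held by the neighbouring ring B carbons C5 and C10; two terminal alkenes on these trans arms can therefore meet in a Thorpe–Ingold-assisted six-ring closure with no heteroatom handle in ring A.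
5. Ring B comes from a cheap anisole by Birch dearomatisation, amine-catalysed enantioselective enone isomerisation (sets C5) and anti conjugate allylation (sets C10); ring order: B (arene-derived), then A (metathesis), then the butenolide (brought in preformed).

Key step: step 6

Remark: the C6 ester of the given SMILES is read as the (E)-2-methylbut-2-enoate (tiglate); labdane numbering is used (ring A: C1–C5 and C10; ring B: C5–C10; side chain C11–C16; C17 is the carboxyl carbon on C8).

Step 1
Reactants: 1 4-bromo-3-methylanisole; 2 isobutyraldehyde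
Product: 3 2-(4-methoxy-2-methylphenyl)-2-methylpropanal
Conditions: Pd(OAc)2 (2 mol %), rac-BINAP (3 mol %), Cs2CO3, dioxane, 80 °C
Reagents that add atoms: none
Why: Palladium-catalysed α-arylation of an aldehyde (oxidative addition of the aryl bromide to zerovalent palladium, enolate binding, C–C reductive elimination) should give the quaternary benzylic aldehyde, because isobutyraldehyde has one α-hydrogen and cannot self-condense; this joins C4 (with both methyl groups and C3) to the future C5.

Step 2
Reactants: 3 2-(4-methoxy-2-methylphenyl)-2-methylpropanal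
Product: 4 1-methoxy-3-methyl-4-(2-methylbut-3-en-2-yl)benzene
Conditions: Ph3PCH3Br, KOt-Bu, THF, 0 to 25 °C
Reagents that add atoms: methyltriphenylphosphonium bromide, C[P+](c1ccccc1)(c1ccccc1)c1ccccc1.[Br-]
Why: Wittig methylenation of a non-enolisable neopentylic aldehyde should be clean and turns C3 into the terminal alkene carbon needed for the ring closure.

Step 3
Reactants: 4 1-methoxy-3-methyl-4-(2-methylbut-3-en-2-yl)benzene
Product: 6 3-methyl-4-(2-methylbut-3-en-2-yl)cyclohex-3-en-1-one, via dihydroanisole 5 (not isolated)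
Conditions: Li, NH3 (l), t-BuOH, THF, −78 to −33 °C; then (CO2H)2, MeOH/H2O, 0 °C
Reagents that add atoms: water, O
Why: Birch reduction of an anisole should protonate the unsubstituted ortho and meta carbons (future C9 and C6) and leave the methoxy- and alkyl-bearing carbons on the two double bonds, the isolated terminal alkene is not reduced by Li/NH3, and mild enol ether hydrolysis then gives the unconjugated β,γ-enone.

Step 4
Reactants: 6 3-methyl-4-(2-methylbut-3-en-2-yl)cyclohex-3-en-1-one
Product: 7 (R)-3-methyl-4-(2-methylbut-3-en-2-yl)cyclohex-2-en-1-one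
Conditions: 9-amino-9-deoxy-epi-cinchona primary–tertiary diamine catalyst (10 mol %, the pseudoenantiomer that leads to R), CF3CO2H (20 mol %), toluene, 0 °C
Reagents that add atoms: none
Why: Amine-catalysed enantioselective isomerisation of a β,γ- to an α,β-unsaturated cyclohexenone: the catalyst should form the dienamine and return the proton to the γ-carbon C5 on one enantioface, which sets the C5 stereocentre under catalyst control, and conjugation plus relief of the cis strain between the tert-alkyl and methyl groups on the tetrasubstituted alkene make the step downhill.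

Step 5
Reactants: 7 (R)-3-methyl-4-(2-methylbut-3-en-2-yl)cyclohex-2-en-1-one
Product: 8 tert-butyldimethyl{[(3S,4S)-3-methyl-4-(2-methylbut-3-en-2-yl)-3-(prop-2-en-1-yl)cyclohex-1-en-1-yl]oxy}silane
Conditions: allylSnBu3, t-BuMe2SiOTf, CH2Cl2, −78 to −40 °C; Et3N quench
Reagents that add atoms: allyltributylstannane, C=CC[Sn](CCCC)(CCCC)CCCC; tert-butyldimethylsilyl trifluoromethanesulfonate, CC(C)(C)[Si](C)(C)OS(=O)(=O)C(F)(F)F
Why: Hosomi–Sakurai-type conjugate allylation under silyl triflate activation: the O-silylated enone should be attacked by the allylstannane at the β-carbon C10 from the face anti to the pseudoaxial C5 substituent (the usual trans addition to 4-substituted cyclohexenones), which sets the quaternary C10 stereocentre under substrate control with the allyl group trans to the C5 arm and traps the product regiospecifically as the C8–C9 silyl enol ether.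

Step 6
Reactants: 8 tert-butyldimethyl{[(3S,4S)-3-methyl-4-(2-methylbut-3-en-2-yl)-3-(prop-2-en-1-yl)cyclohex-1-en-1-yl]oxy}silane
Product: 9 8-(tert-butyldimethylsilyloxy)-4,4,10β-trimethyl-5αH-decalin-2,8-diene (labdane numbering)
Conditions: second-generation Grubbs catalyst RuCl2(=CHPh)(PCy3)(H2IMes) (5 mol %), CH2Cl2 (0.005 M), 40 °C
Reagents that add atoms: none
Why: Ring-closing olefin metathesis: the ruthenium alkylidene should load onto the less hindered allyl terminus (C2), add across the neopentylic vinyl group (C3) through a ruthenacyclobutane and expel ethylene, whose loss drives the closure. The closest known reaction type is the ring-closing metathesis of 1,7-dienes to cyclohexenes that carry an allylic quaternary carbon. Ring A closes as a six-membered carbocycle onto the existing C5–C10 bond of ring B by a [2+2]/retro-[2+2] sequence, so no polar trajectory rule restricts it. No stereocentre is formed; the trans ring fusion is already stored in the anti relationship of the C5 and C10 arms set in step 5, which can both sit equatorial on ring B. The step needs selectivity for the two terminal alkenes over the silyl enol ether C8=C9 and for cyclisation over oligomerisation: the enol ether is trisubstituted and shielded by the quaternary C10, while the C4 gem-dimethyl group and the quaternary C10 hold the chain ends together (Thorpe–Ingold effect) and high dilution disfavours intermolecular metathesis.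

Step 7
Reactants: 9 8-(tert-butyldimethylsilyloxy)-4,4,10β-trimethyl-5αH-decalin-2,8-diene
Product: 10 8-(tert-butyldimethylsilyloxy)-4,4,10β-trimethyl-5αH-decal-8-ene
Conditions: H2 (1 atm), RhCl(PPh3)3 (5 mol %), benzene, 25 °C
Reagents that add atoms: none
Why: Homogeneous hydrogenation with RhCl(PPh3)3 should saturate only the cis-disubstituted C2=C3 alkene, because the trisubstituted silyl enol ether next to the quaternary C10 is too hindered for this catalyst; no stereocentre is formed.

Step 8
Reactants: 10 8-(tert-butyldimethylsilyloxy)-4,4,10β-trimethyl-5αH-decal-8-ene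
Product: 12 9β-allyl-4,4,10β-trimethyl-5αH-decalin-8-one, via 9α-allyl ketone 11 (not isolated)
Conditions: Pd(PPh3)4 (5 mol %), diallyl carbonate, Bu4N[Ph3SiF2] (35 mol %), THF, 25 °C; then NaOMe (0.3 equiv), MeOH, 25 °C
Reagents that add atoms: diallyl carbonate, C=CCOC(=O)OCC=C
Why: Tsuji–Trost allylation of a silyl enol ether: fluoride (then allyloxide) unmasks the regiodefined C8–C9 enolate, which the π-allylpalladium cation should alkylate at C9 from the α face anti to the axial 10β-methyl group, and methoxide then epimerises C9 through the enol to the more stable equatorial 9β-allyl ketone, so the C9 stereocentre is set under thermodynamic control.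

Step 9
Reactants: 12 9β-allyl-4,4,10β-trimethyl-5αH-decalin-8-one
Product: 14 9β-allyl-4,4,10β-trimethyl-5αH-decal-6-en-8-one, via silyl enol ether 13 (not isolated)
Conditions: LiN(i-Pr)2, THF, −78 °C; Me3SiCl; then Pd(OAc)2 (10 mol %), O2 (1 atm), DMSO, 25 °C
Reagents that add atoms: chlorotrimethylsilane, C[Si](C)(C)Cl (silyl group of 13 only; none remains in 14)
Why: Saegusa–Ito dehydrogenation: kinetic deprotonation should take the C7 methylene and not the tertiary C9 hydrogen beside the quaternary C10, and the silyl enol ether then undergoes palladation and β-hydride elimination (oxygen returns zerovalent palladium to divalent palladium) to give the C6=C7 enone, which activates C6.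

Step 10
Reactants: 14 9β-allyl-4,4,10β-trimethyl-5αH-decal-6-en-8-one
Product: 16 9β-allyl-6α-hydroxy-4,4,10β-trimethyl-5αH-decalin-8-one, via boronate 15 (not isolated)
Conditions: CuCl (5 mol %), Xantphos (5 mol %), NaOt-Bu (10 mol %), B2pin2, MeOH, THF, 25 °C; then NaBO3·4H2O, THF/H2O, 25 °C
Reagents that add atoms: bis(pinacolato)diboron, CC1(C)OB(OC1(C)C)B1OC(C)(C)C(C)(C)O1 (boryl group of 15); sodium perborate, [Na+].[O-]OB=O (hydroxyl oxygen of 16)
Why: Copper-catalysed conjugate borylation followed by oxidation with retention: the borylcopper species should add to C6 from the α face, because the β face is screened by the axial 10β- and 4β-methyl groups, so the 6α-oxygen stereocentre is set under substrate control.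

Step 11
Reactants: 16 9β-allyl-6α-hydroxy-4,4,10β-trimethyl-5αH-decalin-8-one
Product: 17 9β-allyl-6α-(tert-butyldimethylsilyloxy)-4,4,10β-trimethyl-5αH-decalin-8-one
Conditions: t-BuMe2SiOTf, 2,6-lutidine, CH2Cl2, −78 to 0 °C
Reagents that add atoms: tert-butyldimethylsilyl trifluoromethanesulfonate, CC(C)(C)[Si](C)(C)OS(=O)(=O)C(F)(F)F
Why: Silyl ether protection with the silyl triflate should be fast even at the hindered C6 position and turns the β-hydroxyl into a poor leaving group before enolisation.

Step 12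
Reactants: 17 9β-allyl-6α-(tert-butyldimethylsilyloxy)-4,4,10β-trimethyl-5αH-decalin-8-one
Product: 18 9β-allyl-6α-(tert-butyldimethylsilyloxy)-4,4,10β-trimethyl-5αH-decal-7-en-8-yl trifluoromethanesulfonate
Conditions: KN(SiMe3)2, THF, −78 °C; PhNTf2
Reagents that add atoms: N-phenylbis(trifluoromethanesulfonimide), O=S(=O)(N(c1ccccc1)S(=O)(=O)C(F)(F)F)C(F)(F)F
Why: Enol triflate formation: the bulky amide should deprotonate the C7 methylene kinetically (C9 is tertiary and neopentylic), the β-silyloxy group should not eliminate at −78 °C, and O-sulfonylation fixes the C7=C8 double bond of the target.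

Step 13
Reactants: 18 9β-allyl-6α-(tert-butyldimethylsilyloxy)-4,4,10β-trimethyl-5αH-decal-7-en-8-yl trifluoromethanesulfonate
Product: 19 2-(trimethylsilyl)ethyl 9β-allyl-6α-(tert-butyldimethylsilyloxy)-4,4,10β-trimethyl-5αH-decal-7-ene-8-carboxylate
Conditions: Pd(OAc)2 (5 mol %), dppf (10 mol %), CO (1 atm), Me3SiCH2CH2OH, Et3N, DMF, 60 °C
Reagents that add atoms: carbon monoxide, [C-]#[O+]; 2-(trimethylsilyl)ethanol, C[Si](C)(C)CCO
Why: Palladium-catalysed alkoxycarbonylation of an enol triflate (oxidative addition to zerovalent palladium, CO insertion, alcoholysis of the acylpalladium) should install C17 as a fluoride-cleavable ester with the C7=C8 alkene in place.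

Step 14
Reactants: 19 2-(trimethylsilyl)ethyl 9β-allyl-6α-(tert-butyldimethylsilyloxy)-4,4,10β-trimethyl-5αH-decal-7-ene-8-carboxylate
Product: 20 2-(trimethylsilyl)ethyl 9β-allyl-6α-hydroxy-4,4,10β-trimethyl-5αH-decal-7-ene-8-carboxylate
Conditions: HF·pyridine, pyridine, THF, 0 to 25 °C
Reagents that add atoms: none
Why: Desilylation with buffered HF·pyridine should free the 6α-hydroxyl while the 2-(trimethylsilyl)ethyl ester, which needs naked fluoride, survives.

Step 15
Reactants: 20 2-(trimethylsilyl)ethyl 9β-allyl-6α-hydroxy-4,4,10β-trimethyl-5αH-decal-7-ene-8-carboxylate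
Product: 21 2-(trimethylsilyl)ethyl 9β-allyl-6α-[(E)-2-methylbut-2-enoyloxy]-4,4,10β-trimethyl-5αH-decal-7-ene-8-carboxylate
Conditions: tigloyl chloride, Et3N, DMAP (cat.), CH2Cl2, 40 °C
Reagents that add atoms: (E)-2-methylbut-2-enoyl chloride (tigloyl chloride), C/C=C(\C)C(Cl)=O
Why: DMAP-catalysed acylation should esterify the hindered equatorial 6α-alcohol with retention at C6, and the (E)-geometry of the thermodynamically preferred tiglate is not at risk.

Step 16
Reactants: 21 2-(trimethylsilyl)ethyl 9β-allyl-6α-[(E)-2-methylbut-2-enoyloxy]-4,4,10β-trimethyl-5αH-decal-7-ene-8-carboxylate; 22 α-methylene-γ-butyrolactone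
Product: 23 2-(trimethylsilyl)ethyl 6α-[(E)-2-methylbut-2-enoyloxy]-4,4,10β-trimethyl-9β-[(2E)-2-(2-oxodihydrofuran-3(2H)-ylidene)ethyl]-5αH-decal-7-ene-8-carboxylate
Conditions: 22 (3 equiv), second-generation Hoveyda–Grubbs catalyst RuCl2(=CH-C6H4-2-O-i-Pr)(H2IMes) (5 mol %), 2,6-dichloro-1,4-benzoquinone (10 mol %), CH2Cl2, 40 °C
Reagents that add atoms: none
Why: Olefin cross-metathesis between the monosubstituted allyl alkene and the 1,1-disubstituted electron-poor α-methylene lactone should favour the cross product, since the trisubstituted enoate and tiglate alkenes are inert and the benzoquinone suppresses ruthenium hydride-mediated alkene migration; the (E)-alkylidene lactone is expected.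

Step 17
Reactants: 23 2-(trimethylsilyl)ethyl 6α-[(E)-2-methylbut-2-enoyloxy]-4,4,10β-trimethyl-9β-[(2E)-2-(2-oxodihydrofuran-3(2H)-ylidene)ethyl]-5αH-decal-7-ene-8-carboxylate
Product: 24 2-(trimethylsilyl)ethyl 6α-[(E)-2-methylbut-2-enoyloxy]labda-7,13-dien-16,15-olid-17-oate
Conditions: RhCl3·3H2O (10 mol %), EtOH, 75 °C
Reagents that add atoms: none
Why: Rhodium hydride-mediated double-bond migration (addition–elimination) should move the exocyclic C12=C13 alkene into the lactone ring to give the more stable endocyclic α-alkyl butenolide (C13=C14), a known exo-to-endo isomerisation of α-alkylidene-γ-butyrolactones, while the conjugated C7=C8 and tiglate alkenes have no lower-energy position to reach.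

Step 18
Reactants: 24 2-(trimethylsilyl)ethyl 6α-[(E)-2-methylbut-2-enoyloxy]labda-7,13-dien-16,15-olid-17-oate
Product: 25 6α-[(E)-2-methylbut-2-enoyloxy]labda-7,13-dien-16,15-olid-17-oic acid (CNP0245290.2)
Conditions: Bu4NF, THF, 0 °C; dilute HCl work-up
Reagents that add atoms: none
Why: Fluoride attack on silicon triggers β-elimination of the 2-(trimethylsilyl)ethyl ester (loss of ethylene and Me3SiF), which should free the C17 acid without touching the tiglate or the butenolide.

Compound list
1 | 4-bromo-3-methylanisole | COc1ccc(Br)c(C)c1 | starting material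
2 | isobutyraldehyde | CC(C)C=O | starting material
3 | 2-(4-methoxy-2-methylphenyl)-2-methylpropanal | COc1ccc(C(C)(C)C=O)c(C)c1 | intermediate
4 | 1-methoxy-3-methyl-4-(2-methylbut-3-en-2-yl)benzene | COc1ccc(C(C)(C)C=C)c(C)c1 | intermediate
5 | 1-methoxy-5-methyl-4-(2-methylbut-3-en-2-yl)cyclohexa-1,4-diene | COC1=CCC(C(C)(C)C=C)=C(C)C1 | intermediate
6 | 3-methyl-4-(2-methylbut-3-en-2-yl)cyclohex-3-en-1-one | O=C1CCC(C(C)(C)C=C)=C(C)C1 | intermediate
7 | (R)-3-methyl-4-(2-methylbut-3-en-2-yl)cyclohex-2-en-1-one | C=CC(C)(C)[C@@H]1CCC(=O)C=C1C | intermediate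
8 | tert-butyldimethyl{[(3S,4S)-3-methyl-4-(2-methylbut-3-en-2-yl)-3-(prop-2-en-1-yl)cyclohex-1-en-1-yl]oxy}silane (allyl trans to the tert-alkyl group) | C=CC(C)(C)[C@@H]1CCC(O[Si](C)(C)C(C)(C)C)=C[C@@]1(C)CC=C | intermediate
9 | 8-(tert-butyldimethylsilyloxy)-4,4,10β-trimethyl-5αH-decalin-2,8-diene (trans-fused; C2=C3 and C8=C9) | CC(C)(C)[Si](C)(C)OC1=C[C@@]2(C)CC=CC(C)(C)[C@@H]2CC1 | intermediate
10 | 8-(tert-butyldimethylsilyloxy)-4,4,10β-trimethyl-5αH-decal-8-ene (C8=C9) | CC(C)(C)[Si](C)(C)OC1=C[C@@]2(C)CCCC(C)(C)[C@@H]2CC1 | intermediate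
11 | 9α-allyl-4,4,10β-trimethyl-5αH-decalin-8-one | O=C1CC[C@H]2C(C)(C)CCC[C@]2(C)[C@@H]1CC=C | intermediate
12 | 9β-allyl-4,4,10β-trimethyl-5αH-decalin-8-one | O=C1CC[C@H]2C(C)(C)CCC[C@]2(C)[C@H]1CC=C | intermediate
13 | 9β-allyl-4,4,10β-trimethyl-8-(trimethylsilyloxy)-5αH-decal-7-ene | C[Si](C)(C)OC1=CC[C@H]2C(C)(C)CCC[C@]2(C)[C@H]1CC=C | intermediate
14 | 9β-allyl-4,4,10β-trimethyl-5αH-decal-6-en-8-one | O=C1C=C[C@H]2C(C)(C)CCC[C@]2(C)[C@H]1CC=C | intermediate
15 | 9β-allyl-4,4,10β-trimethyl-6α-(4,4,5,5-tetramethyl-1,3,2-dioxaborolan-2-yl)-5αH-decalin-8-one | O=C1C[C@H](B3OC(C)(C)C(C)(C)O3)[C@H]2C(C)(C)CCC[C@]2(C)[C@H]1CC=C | intermediate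
16 | 9β-allyl-6α-hydroxy-4,4,10β-trimethyl-5αH-decalin-8-one | O=C1C[C@H](O)[C@H]2C(C)(C)CCC[C@]2(C)[C@H]1CC=C | intermediate
17 | 9β-allyl-6α-(tert-butyldimethylsilyloxy)-4,4,10β-trimethyl-5αH-decalin-8-one | O=C1C[C@H](O[Si](C)(C)C(C)(C)C)[C@H]2C(C)(C)CCC[C@]2(C)[C@H]1CC=C | intermediate
18 | 9β-allyl-6α-(tert-butyldimethylsilyloxy)-4,4,10β-trimethyl-5αH-decal-7-en-8-yl trifluoromethanesulfonate | O=S(=O)(OC1=C[C@H](O[Si](C)(C)C(C)(C)C)[C@H]2C(C)(C)CCC[C@]2(C)[C@H]1CC=C)C(F)(F)F | intermediate
19 | 2-(trimethylsilyl)ethyl 9β-allyl-6α-(tert-butyldimethylsilyloxy)-4,4,10β-trimethyl-5αH-decal-7-ene-8-carboxylate | C[Si](C)(C)CCOC(=O)C1=C[C@H](O[Si](C)(C)C(C)(C)C)[C@H]2C(C)(C)CCC[C@]2(C)[C@H]1CC=C | intermediate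
20 | 2-(trimethylsilyl)ethyl 9β-allyl-6α-hydroxy-4,4,10β-trimethyl-5αH-decal-7-ene-8-carboxylate | C[Si](C)(C)CCOC(=O)C1=C[C@H](O)[C@H]2C(C)(C)CCC[C@]2(C)[C@H]1CC=C | intermediate
21 | 2-(trimethylsilyl)ethyl 9β-allyl-6α-[(E)-2-methylbut-2-enoyloxy]-4,4,10β-trimethyl-5αH-decal-7-ene-8-carboxylate | C[Si](C)(C)CCOC(=O)C1=C[C@H](OC(=O)/C(C)=C/C)[C@H]2C(C)(C)CCC[C@]2(C)[C@H]1CC=C | intermediate
22 | α-methylene-γ-butyrolactone (3-methylidenedihydrofuran-2(3H)-one) | C=C1CCOC1=O | starting material
23 | 2-(trimethylsilyl)ethyl 6α-[(E)-2-methylbut-2-enoyloxy]-4,4,10β-trimethyl-9β-[(2E)-2-(2-oxodihydrofuran-3(2H)-ylidene)ethyl]-5αH-decal-7-ene-8-carboxylate | C[Si](C)(C)CCOC(=O)C1=C[C@H](OC(=O)/C(C)=C/C)[C@H]2C(C)(C)CCC[C@]2(C)[C@H]1C/C=C3/C(=O)OCC3 | intermediate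
24 | 2-(trimethylsilyl)ethyl 6α-[(E)-2-methylbut-2-enoyloxy]labda-7,13-dien-16,15-olid-17-oate | C[Si](C)(C)CCOC(=O)C1=C[C@H](OC(=O)/C(C)=C/C)[C@H]2C(C)(C)CCC[C@]2(C)[C@H]1CCC3=CCOC3=O | intermediate
25 | 6α-[(E)-2-methylbut-2-enoyloxy]labda-7,13-dien-16,15-olid-17-oic acid (CNP0245290.2) | C/C=C(\C)C(=O)O[C@H]1C=C(C(=O)O)[C@H](CCC2=CCOC2=O)[C@@]2(C)CCCC(C)(C)[C@H]12 | target

Total step count: 18 steps.
Longest linear sequence: 18 steps (from 1 to 25).

Steps most likely to fail

Step 4. Enantioface discrimination in the protonation of C5 may be incomplete, because this carbon carries a tert-alkyl group, and uncatalysed conjugation could erode the selectivity. The fallback sets out from 6 and comes back at 7. Catalytic DBU in CH2Cl2 should conjugate 6 to racemic 3-methyl-4-(2-methylbut-3-en-2-yl)cyclohex-2-en-1-one F1. A reagent-controlled CBS reduction (chiral oxazaborolidine, BH3·SMe2) should then convert the two enantiomers into diastereomeric cis and trans allylic alcohols of one carbinol configuration, which are separated by chromatography. The diastereomer derived from the (R)-enone, (1S,4R)-3-methyl-4-(2-methylbut-3-en-2-yl)cyclohex-2-en-1-ol F2, is oxidised with MnO2 to 7.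

Step 5. C–C bond formation at the fully substituted β-carbon next to the tert-alkyl-bearing C5 may stall, or 1,2-addition may compete. The fallback sets out from 7 and comes back at 8. A Mukaiyama–Michael addition of the smaller and more nucleophilic tert-butyl[(1-methoxyethenyl)oxy]dimethylsilane (catalytic t-BuMe2SiOTf, CH2Cl2, −78 °C) should give methyl {(1S,6S)-3-[(tert-butyldimethylsilyl)oxy]-1-methyl-6-(2-methylbut-3-en-2-yl)cyclohex-2-en-1-yl}acetate F3 with the same anti selectivity. Reduction with (i-Bu)2AlH at −78 °C should give {(1S,6S)-3-[(tert-butyldimethylsilyl)oxy]-1-methyl-6-(2-methylbut-3-en-2-yl)cyclohex-2-en-1-yl}acetaldehyde F4, and Wittig methylenation (Ph3PCH3Br, KOt-Bu) gives 8.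

Step 17. The double-bond migration may stall at an exo/endo equilibrium or run toward C11. The fallback sets out from 21 and comes back at 24, bypassing 23. Lemieux–Johnson cleavage of the terminal alkene (OsO4 cat., NaIO4, 2,6-lutidine) should give 2-(trimethylsilyl)ethyl 6α-[(E)-2-methylbut-2-enoyloxy]-4,4,10β-trimethyl-9β-(2-oxoethyl)-5αH-decal-7-ene-8-carboxylate F5. NaBH4 reduction gives the 9β-(2-hydroxyethyl) analogue F6, and the Appel reaction (I2, PPh3, imidazole) gives the 9β-(2-iodoethyl) analogue F7. Zinc insertion (Zn, LiCl, THF) gives the 9β-[2-(iodozincio)ethyl] analogue F8. Negishi coupling of F8 with 3-bromofuran-2(5H)-one (Pd(OAc)2, SPhos) forms the C12–C13 bond directly on the endocyclic butenolide and gives 24.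

Further compounds
F1 | step 4 | racemic 3-methyl-4-(2-methylbut-3-en-2-yl)cyclohex-2-en-1-one | C=CC(C)(C)C1CCC(=O)C=C1C
F2 | step 4 | (1S,4R)-3-methyl-4-(2-methylbut-3-en-2-yl)cyclohex-2-en-1-ol | C=CC(C)(C)[C@@H]1CC[C@H](O)C=C1C
F3 | step 5 | methyl {(1S,6S)-3-[(tert-butyldimethylsilyl)oxy]-1-methyl-6-(2-methylbut-3-en-2-yl)cyclohex-2-en-1-yl}acetate | C=CC(C)(C)[C@@H]1CCC(O[Si](C)(C)C(C)(C)C)=C[C@@]1(C)CC(=O)OC
F4 | step 5 | {(1S,6S)-3-[(tert-butyldimethylsilyl)oxy]-1-methyl-6-(2-methylbut-3-en-2-yl)cyclohex-2-en-1-yl}acetaldehyde | C=CC(C)(C)[C@@H]1CCC(O[Si](C)(C)C(C)(C)C)=C[C@@]1(C)CC=O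
F5 | step 17 | 2-(trimethylsilyl)ethyl 6α-[(E)-2-methylbut-2-enoyloxy]-4,4,10β-trimethyl-9β-(2-oxoethyl)-5αH-decal-7-ene-8-carboxylate | C[Si](C)(C)CCOC(=O)C1=C[C@H](OC(=O)/C(C)=C/C)[C@H]2C(C)(C)CCC[C@]2(C)[C@H]1CC=O
F6 | step 17 | 2-(trimethylsilyl)ethyl 9β-(2-hydroxyethyl)-6α-[(E)-2-methylbut-2-enoyloxy]-4,4,10β-trimethyl-5αH-decal-7-ene-8-carboxylate | C[Si](C)(C)CCOC(=O)C1=C[C@H](OC(=O)/C(C)=C/C)[C@H]2C(C)(C)CCC[C@]2(C)[C@H]1CCO
F7 | step 17 | 2-(trimethylsilyl)ethyl 9β-(2-iodoethyl)-6α-[(E)-2-methylbut-2-enoyloxy]-4,4,10β-trimethyl-5αH-decal-7-ene-8-carboxylate | C[Si](C)(C)CCOC(=O)C1=C[C@H](OC(=O)/C(C)=C/C)[C@H]2C(C)(C)CCC[C@]2(C)[C@H]1CCI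
F8 | step 17 | 2-(trimethylsilyl)ethyl 9β-[2-(iodozincio)ethyl]-6α-[(E)-2-methylbut-2-enoyloxy]-4,4,10β-trimethyl-5αH-decal-7-ene-8-carboxylate | C[Si](C)(C)CCOC(=O)C1=C[C@H](OC(=O)/C(C)=C/C)[C@H]2C(C)(C)CCC[C@]2(C)[C@H]1CC[Zn]I
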